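Divide Wednesday's charge by Thursday's and you get 4.12; divide Thursday's slope in percent per hour by Wednesday's, both taken from 10.0 h on, and you get 3.33.

| flask | solid substrate | gas phase | remark | time |
|---|---|---|---|---|
| Thursday's | 0.17 M | 12 mM (held) | run made earlier |  |
| Wednesday's | 0.70 M | 12 mM (held) | run made earlier |  |
| flask | 0.35 M | 12 mM (held) |  | 25 h |

- Thursday's (time / h: target / %, solid substrate / %): 5.00: 3.3, 93.5; 10.0: 11.2, 84.3; 15.0: 18.4, 76.9; 20.0: 25.3, 68.9; 25.0: 31.8, 60.2; 30.0: 37.8, 55.7
- Wednesday's (time / h: target / %, solid substrate / %): 2.50: 1.1, 98.3; 4.00: 1.0, 99.2; 6.00: 2.1, 96.9; 10.0: 2.1, 95.1; 20.0: 6.6, 91.6; 30.0: 10.1, 89.1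

(each reading ± 1 percentage point)

- solid substrate is a solid; its amount is given per volume of the solution
- at the start none of the gas phase is in solution
- at the start none of the solid substrate is in solution

- dusk: doubling the transfer coefficient of the gas phase, all else as stated
- dawn: doubling the solubility of the solid substrate, all else as stated
- autumn: doubling the dissolution coefficient of the solid substrate, all else as stated
- summer: doubling the saturation concentration of gas phase, all else as stated

- how much target there is at 25 h, in percent of the solid substrate charged
- the change that raises the amount of target at 25 h, in percent of the solid substrate charged most ("none" if none brings more than 2 percentage points) (dusk / dawn / autumn / summer / none)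
- amount of target at 25 h, in percent of the solid substrate charged, after dusk

Those two ratios lie close, so multiply slope by charge. Thursday's run makes 2.26 mM h⁻¹ of target on its straight stretch: call this the feed, a rate of zero order in the solid. Wednesday's run gives 2.80 mM h⁻¹, give or take 0.495 mM h⁻¹, while Thursday's is good to 0.120 mM h⁻¹, so keep Thursday's.

Now climb the times of the asked flask. Lowest stands the lag, 1.58 h, read by running Thursday's line back to no target; during it, solid enters solution and target trails. Next stands the asked 25 h, with target climbing along the line. Highest stands the time the feed needs to use up this flask's charge, 155 h, longer than the asked time, so solid remains at the reading. Feed times the time after the lag, over the charge, gives my figure: 15.1%.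

The forecast gives 15.3%, a little more than my figure, names dawn and puts dusk at 17%, holding that “raising solubility should raise the rate most directly”.

The flask gives 15.3%, which is a feed of 2.28 mM h⁻¹ against the 2.26 mM h⁻¹ read from Thursday's run. The change dawn adds 14 percentage points, and dusk leaves 15.3%, a gain of 0 points.

    gas phase ⇌ dissolved gas, rate k1*(csat - [dissolved gas]) (kL = 0.0340 s⁻¹)
    starting material + dissolved gas → target (k = 0.0100 L mol⁻¹ s⁻¹)
    starting material ⇌ dormant form (K = 1.00, k = 5.90 × 10⁻⁶ s⁻¹)
    starting material + target → side product (k = 1.30 × 10⁻⁴ L mol⁻¹ s⁻¹)
    solid substrate ⇌ starting material, rate k5*(cs5 - [starting material]) while solid is left; crystals form when [starting material] > cs5 (solubility = 17.0 mM, k = 6.00 × 10⁻⁵ s⁻¹)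

Compare what each step can deliver by 25 h into a solution kept empty: the crossing of gas into solution 10491%, the dissolving of solid 26.2%. At 10.6 h the ratio of starting material made to used is 0.999, a quasi-steady state, with 1.55% of the charge standing as starting material at 12.5 h. Now take the neighbour flask with 0.14 M of solid, read at 25.0 h: the same feed over its charge gives 37.8%, and the computed flask gives 38.2%.

The readings are calculated from invented constants; scatter was added.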